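(The rate constants come from no measurement; the run is a simulation.)

starting complex 1.7 M; incoming ligand 1.36 M; leaving ligand 0.850 M; capture agent 0.0850 M; time 20 h

1. at 20 h, what has stopped the reaction, if anything has (it is still moving / the incoming ligand has run out first / forward and back rates have come level / all of the starting complex has reacted)
2. the complex with one exchanged standing at 20 h, as a percentage of the starting complex charged
3. the trapped intermediate standing at 20 h, as a percentage of the starting complex charged

- the reaction counts as stopped when no species that holds the starting complex changes by six tenths of a point or more over the second half of the time
- run time (flask): 20 h

    starting complex + incoming ligand ⇌ leaving ligand + complex with one exchanged (K1 = 0.80, k1 = 0.0087 L mol⁻¹ s⁻¹)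
    complex with one exchanged + incoming ligand ⇌ leaving ligand + complex with two exchanged (K2 = 0.23, k2 = 0.057 L mol⁻¹ s⁻¹)
    complex with two exchanged + incoming ligand ⇌ leaving ligand + complex with three exchanged (K3 = 0.58, k3 = 0.0042 L mol⁻¹ s⁻¹)
    complex with three exchanged + incoming ligand ⇌ leaving ligand + complex with four exchanged (K4 = 1.0, k4 = 0.084 L mol⁻¹ s⁻¹)
    complex with one exchanged + capture agent → trapped intermediate (k5 = 0.0072 L mol⁻¹ s⁻¹)

A one-step world has one arrow and one end to reckon. This flask has a ladder of reversible exchanges, in which the incoming ligand replaces the leaving ligand on the complex stage by stage, and a side exit, in which the capture agent irreversibly turns the complex with one exchanged into the trapped intermediate.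

Does the ladder have time to balance? The exchange out of the complex with two exchanged has the smallest forward constant, 0.0042 L mol⁻¹ s⁻¹. With the incoming ligand as charged, that forward step alone gives a time of 2.92 min, far shorter than the 20 h allowed. So my reckoning expects forward and back rates to have come level well before the end.

How much can the side exit take? Each trapped intermediate costs one capture agent, and the capture agent is charged in a smaller amount than the starting complex, so it is the limiting reagent of this exit. Its balance gives the capture ceiling, the charged capture agent as a share of the charged starting complex: 5.00 %.

Is the ceiling reached in time? Even with the complex with one exchanged standing no higher than the capture agent's charge, the capture time is 27.2 min, far shorter than the run. My reckoning therefore puts the trapped intermediate at the ceiling.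

The forecast says forward and back rates have come level, with 26 % of the complex with one exchanged and 5 % of the trapped intermediate, holding of the capture agent that “it is fully used and locks up 0.085 M (5%) of the complex”.

The simulation gives forward and back rates have come level, with 24.8 % of the complex with one exchanged and 5.00 % of the trapped intermediate.

In this flask the trapped intermediate stands at the ceiling of 5.00 %. The capture agent's half-life, read at 0.00558 h, was 0.11 h, and 0 % of its charge remains at 20.0 h. The ceiling leaves 95.0 % of the complex for the ladder, whose forms together hold 95.0 %.

In the neighbour flask with 0.42 M of starting complex and the same capture agent, the ceiling is 20.2 %. The simulation gives 20.2 % of the trapped intermediate there, with 0 % of the capture agent left.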